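**Plan**

- Retrosynthesis: the two allyl ethers, the O3 silyl ether and the C4 hydride are removed first. Ring C is then cut at O1–C8a and C4–C4a in one operation, leaving a ring A aryne and an open C2–C3–C4 hydroxy ester, which is cut at C2–C3 (aldol).
- Enabling feature: O1 and C4 are bonded to the neighbouring ring A carbons C8a and C4a, the pattern of an aryne, and the C5 methoxy group beside C4a polarises that aryne so that an oxygen nucleophile enters at C8a.
- Forward order: ring A (from 5-methoxyresorcinol) receives the C8 prenyl group, then bromine (later SiMe3) at C4a and a triflate on the C8a oxygen. Ring B arrives with 4-allyloxybenzaldehyde in the aldol that joins C2 to C3, and ring C is closed last by the aryne annulation.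
- Stereochemistry: C2 and C3 come from an auxiliary-controlled anti glycolate aldol and pass through the annulation unchanged (O-arylation with retention). C4 is set by bulky-hydride delivery anti to the O3 silyl ether.

Key step: step 11

Remark: ring atoms carry flavan numbering (O1, C2–C4, C4a, C5–C8, C8a) from the first step on; the butane-2,3-diacetal of glycolic acid 15 and 4-allyloxybenzaldehyde 16 are taken as purchased.

**Route**

Step 1
Reactants: 1 5-methoxyresorcinol
Product: 2 1-methoxy-3,5-bis(methoxymethoxy)benzene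
Conditions: MOMCl, i-Pr2NEt, CH2Cl2, 0 °C → rt
Reagents that add atoms: chloromethyl methyl ether (MOMCl), COCCl
Why: Base-mediated O-alkylation of both phenols (Williamson-type ether formation) installs the two MOM groups that later direct both ring lithiations.

Step 2
Reactants: 2 1-methoxy-3,5-bis(methoxymethoxy)benzene; 3 prenyl bromide
Product: 5 5-methoxy-1,3-bis(methoxymethoxy)-2-(3-methylbut-2-enyl)benzene, via aryllithium 4 (not isolated)
Conditions: n-BuLi, THF, 0 °C; CuBr·SMe2 (10 mol %), 3, −78 °C → rt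
Reagents that add atoms: none
Why: Directed ortho-metalation removes the proton flanked by both MOM ethers (cooperative chelation), and copper-catalysed SN2 alkylation of the aryllithium with prenyl bromide should give the linear C8 prenyl arene.

Step 3
Reactants: 5 5-methoxy-1,3-bis(methoxymethoxy)-2-(3-methylbut-2-enyl)benzene
Product: 7 2-bromo-1-methoxy-3,5-bis(methoxymethoxy)-4-(3-methylbut-2-enyl)benzene, via aryllithium 6 (not isolated)
Conditions: n-BuLi, TMEDA, THF, −20 → 0 °C; BrCCl2CCl2Br, −78 °C → rt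
Reagents that add atoms: 1,2-dibromo-1,1,2,2-tetrachloroethane, BrC(Cl)(Cl)C(Cl)(Cl)Br
Why: A second directed ortho-metalation at one of the two equivalent positions between a MOM ether and the methoxy group (the future C4a), followed by bromine transfer from the polyhaloethane to the aryllithium, places bromine without any electrophilic bromine that would attack the prenyl alkene.

Step 4
Reactants: 7 2-bromo-1-methoxy-3,5-bis(methoxymethoxy)-4-(3-methylbut-2-enyl)benzene
Product: 8 4-bromo-5-methoxy-2-(3-methylbut-2-enyl)benzene-1,3-diol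
Conditions: HCl (1.25 M in MeOH), rt
Reagents that add atoms: none
Why: Acid-catalysed acetal methanolysis cleaves both MOM ethers under dilute, room-temperature conditions of the kind that ortho-prenyl phenols are known to tolerate without cyclising to chromans.

Step 5
Reactants: 8 4-bromo-5-methoxy-2-(3-methylbut-2-enyl)benzene-1,3-diol
Product: 9 4-bromo-5-methoxy-2-(3-methylbut-2-enyl)-1,3-bis(trimethylsilyloxy)benzene
Conditions: (Me3Si)2NH, THF, 70 °C; evaporate
Reagents that add atoms: hexamethyldisilazane, C[Si](C)(C)N[Si](C)(C)C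
Why: Silylation of both phenols by the disilazane, with ammonia as the only by-product, is the standard preparation of an ortho-bromoaryl silyl ether for a retro-Brook sequence.

Step 6
Reactants: 9 4-bromo-5-methoxy-2-(3-methylbut-2-enyl)-1,3-bis(trimethylsilyloxy)benzene
Product: 13 3-hydroxy-5-methoxy-2-(3-methylbut-2-enyl)-6-(trimethylsilyl)phenyl triflate, via aryllithium 10 (not isolated), via lithium phenoxide 11 (not isolated), via silyl ether triflate 12 (not isolated)
Conditions: n-BuLi, THF, −78 °C; Tf2O, −78 → 0 °C; aq. citric acid, rt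
Reagents that add atoms: triflic anhydride, O=S(=O)(OS(=O)(=O)C(F)(F)F)C(F)(F)F
Why: Bromine–lithium exchange and the anionic 1,3 O→C silyl shift (retro-Brook rearrangement) move SiMe3 from the C8a oxygen to C4a and unmask only that phenoxide, which Tf2O traps, while the untouched silyl ether on O7 is hydrolysed on work-up, so the two phenols are told apart.

Step 7
Reactants: 13 3-hydroxy-5-methoxy-2-(3-methylbut-2-enyl)-6-(trimethylsilyl)phenyl triflate
Product: 14 3-(allyloxy)-5-methoxy-2-(3-methylbut-2-enyl)-6-(trimethylsilyl)phenyl triflate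
Conditions: allyl bromide, K2CO3, acetone, rt
Reagents that add atoms: allyl bromide, C=CCBr
Why: Williamson etherification of the remaining O7 phenol under mild carbonate conditions should leave the aryl triflate and the aryl silane intact.

Step 8
Reactants: 15 (5S,6S)-5,6-dimethoxy-5,6-dimethyl-1,4-dioxan-2-one; 16 4-(allyloxy)benzaldehyde
Product: 18 (3R,5S,6S)-3-[(R)-[4-(allyloxy)phenyl](hydroxy)methyl]-5,6-dimethoxy-5,6-dimethyl-1,4-dioxan-2-one, via lithium enolate 17 (not isolated)
Conditions: LiN(SiMe3)2, THF, −78 °C; 16, −78 °C; AcOH quench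
Reagents that add atoms: none
Why: In this lithium enolate aldol addition the lactone ring fixes the E-enolate, a closed chair transition state should therefore give the anti adduct, and the aldehyde approaches the face opposite the axial C5 methoxy group of the diacetal, which sets the future C3 as R and the future C2 as R.

Step 9
Reactants: 18 (3R,5S,6S)-3-[(R)-[4-(allyloxy)phenyl](hydroxy)methyl]-5,6-dimethoxy-5,6-dimethyl-1,4-dioxan-2-one
Product: 19 methyl (2R,3R)-3-[4-(allyloxy)phenyl]-2,3-dihydroxypropanoate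
Conditions: TMSCl (0.3 equiv), MeOH, rt
Reagents that add atoms: methanol, CO
Why: Acid-catalysed transacetalisation and lactone methanolysis release the anti diol as its methyl ester, with HCl generated only in catalytic amount so that the electron-rich benzylic alcohol is not ionised.

Step 10
Reactants: 19 methyl (2R,3R)-3-[4-(allyloxy)phenyl]-2,3-dihydroxypropanoate
Product: 20 methyl (2R,3R)-3-[4-(allyloxy)phenyl]-2-(tert-butyldimethylsilyloxy)-3-hydroxypropanoate
Conditions: TBSCl, imidazole, DMF, −20 → 0 °C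
Reagents that add atoms: tert-butyldimethylsilyl chloride, CC(C)(C)[Si](C)(C)Cl
Why: Imidazole-assisted silyl ether formation should go first to the C2 hydroxyl, which is alpha to the ester and therefore the more acidic and less hindered of the two, as in related 2,3-dihydroxy-3-arylpropanoates.

Step 11
Reactants: 14 3-(allyloxy)-5-methoxy-2-(3-methylbut-2-enyl)-6-(trimethylsilyl)phenyl triflate; 20 methyl (2R,3R)-3-[4-(allyloxy)phenyl]-2-(tert-butyldimethylsilyloxy)-3-hydroxypropanoate
Product: 24 (2R,3R)-7-(allyloxy)-2-[4-(allyloxy)phenyl]-3-(tert-butyldimethylsilyloxy)-5-methoxy-8-(3-methylbut-2-enyl)chroman-4-one, via trimethylsilyl ether 21 (not isolated), via aryne 22 (not isolated), via aryl anion 23 (not isolated)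
Conditions: 20, (Me3Si)2NH, TMSCl (cat.), THF, 40 °C, evaporate; then 14, KF, 18-crown-6, THF, −20 °C → rt; pH 7 buffer
Reagents that add atoms: none
Why: Proposed new method: fluoride strips the O–SiMe3 group of 21 and the C–SiMe3 group of 14 in the same aprotic solution, so the secondary alkoxide and the 3-methoxyaryne 22 appear together with no proton donor present; the alkoxide adds to C8a and the C4a aryl anion 23 then attacks the methyl ester and expels methoxide. The closest known reaction type is the fluoride-induced annulation of ortho-silylaryl triflates with methyl salicylates to xanthones, where oxygen addition to the aryne is followed by intramolecular acylation of the aryl anion; here an aliphatic aldol alkoxide takes the place of the phenoxide. Ring C closes by a 6-exo-trig acyl substitution that forms C4–C4a directly after O1–C8a. No stereocentre is created: the C2 oxygen is arylated with retention and C3 is untouched, so the anti aldol pattern becomes the 2,3-trans (2R,3R) chromanone, which is also the thermodynamically preferred epimer should C3 enolise. The step needs attack at C8a and not at C4a, which the inductive distortion of the aryne by the C5 methoxy group (the anion develops next to it) should secure against the weaker opposing influence of the C8 prenyl group and the C7 oxygen. It also needs aryne capture faster than retro-aldol or 1,2-silyl shift of the alkoxide and acylation faster than protonation, which the in-situ release of the alkoxide from its silyl ether, the absence of O–H groups and the low temperature are meant to secure.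

Step 12
Reactants: 24 (2R,3R)-7-(allyloxy)-2-[4-(allyloxy)phenyl]-3-(tert-butyldimethylsilyloxy)-5-methoxy-8-(3-methylbut-2-enyl)chroman-4-one
Product: 25 (2R,3S,4S)-7-(allyloxy)-2-[4-(allyloxy)phenyl]-3-(tert-butyldimethylsilyloxy)-5-methoxy-8-(3-methylbut-2-enyl)chroman-4-ol
Conditions: LiBH(s-Bu)3 (L-Selectride), THF, −78 °C; aq. NH4Cl
Reagents that add atoms: none
Why: In this diastereoselective bulky-hydride ketone reduction the tri-sec-butylborohydride should approach C4 from the face opposite the neighbouring equatorial silyloxy group (equatorial attack, as with 2-substituted cyclohexanones and with flavan-3-ones), giving the pseudo-axial 4-hydroxyl cis to O3 and setting C4 as S.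

Step 13
Reactants: 25 (2R,3S,4S)-7-(allyloxy)-2-[4-(allyloxy)phenyl]-3-(tert-butyldimethylsilyloxy)-5-methoxy-8-(3-methylbut-2-enyl)chroman-4-ol
Product: 26 (2R,3S,4S)-7-(allyloxy)-2-[4-(allyloxy)phenyl]-5-methoxy-8-(3-methylbut-2-enyl)chromane-3,4-diol
Conditions: Bu4NF, AcOH, THF, 0 °C → rt
Reagents that add atoms: none
Why: Fluoride cleavage of the secondary silyl ether, buffered with acetic acid and carried out while both phenols are still masked, should free O3 without exposing the benzylic C4 alcohol to strong base.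

Step 14
Reactants: 26 (2R,3S,4S)-7-(allyloxy)-2-[4-(allyloxy)phenyl]-5-methoxy-8-(3-methylbut-2-enyl)chromane-3,4-diol
Product: 27 5-O-methyl-8-prenylafzelechin-4β-ol
Conditions: Pd(PPh3)4 (5 mol %), morpholine, THF, rt; neutral work-up
Reagents that add atoms: none
Why: In this Tsuji–Trost-type deallylation zerovalent palladium ionises only the two aryl allyl ethers to π-allyl complexes that morpholine captures, under neutral conditions that should leave the prenyl group and the acid-sensitive benzylic diol untouched.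

**Compound list**

1 | 5-methoxyresorcinol | COc1cc(O)cc(O)c1 | starting material
2 | 1-methoxy-3,5-bis(methoxymethoxy)benzene | COCOc1cc(OC)cc(OCOC)c1 | intermediate
3 | prenyl bromide (1-bromo-3-methylbut-2-ene) | CC(C)=CCBr | starting material
4 | 4-methoxy-2,6-bis(methoxymethoxy)phenyllithium | [Li]c1c(OCOC)cc(OC)cc1OCOC | intermediate (not isolated)
5 | 5-methoxy-1,3-bis(methoxymethoxy)-2-(3-methylbut-2-enyl)benzene | COCOc1cc(OC)cc(OCOC)c1CC=C(C)C | intermediate
6 | 6-methoxy-2,4-bis(methoxymethoxy)-3-(3-methylbut-2-enyl)phenyllithium | COc1cc(OCOC)c(CC=C(C)C)c(OCOC)c1[Li] | intermediate (not isolated)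
7 | 2-bromo-1-methoxy-3,5-bis(methoxymethoxy)-4-(3-methylbut-2-enyl)benzene | COc1cc(OCOC)c(CC=C(C)C)c(OCOC)c1Br | intermediate
8 | 4-bromo-5-methoxy-2-(3-methylbut-2-enyl)benzene-1,3-diol | COc1cc(O)c(CC=C(C)C)c(O)c1Br | intermediate
9 | 4-bromo-5-methoxy-2-(3-methylbut-2-enyl)-1,3-bis(trimethylsilyloxy)benzene | COc1cc(O[Si](C)(C)C)c(CC=C(C)C)c(O[Si](C)(C)C)c1Br | intermediate
10 | 6-methoxy-3-(3-methylbut-2-enyl)-2,4-bis(trimethylsilyloxy)phenyllithium | COc1cc(O[Si](C)(C)C)c(CC=C(C)C)c(O[Si](C)(C)C)c1[Li] | intermediate (not isolated)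
11 | lithium 5-methoxy-2-(3-methylbut-2-enyl)-6-(trimethylsilyl)-3-(trimethylsilyloxy)phenoxide | COc1cc(O[Si](C)(C)C)c(CC=C(C)C)c(O[Li])c1[Si](C)(C)C | intermediate (not isolated)
12 | 5-methoxy-2-(3-methylbut-2-enyl)-6-(trimethylsilyl)-3-(trimethylsilyloxy)phenyl triflate | COc1cc(O[Si](C)(C)C)c(CC=C(C)C)c(OS(=O)(=O)C(F)(F)F)c1[Si](C)(C)C | intermediate (not isolated)
13 | 3-hydroxy-5-methoxy-2-(3-methylbut-2-enyl)-6-(trimethylsilyl)phenyl triflate | COc1cc(O)c(CC=C(C)C)c(OS(=O)(=O)C(F)(F)F)c1[Si](C)(C)C | intermediate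
14 | 3-(allyloxy)-5-methoxy-2-(3-methylbut-2-enyl)-6-(trimethylsilyl)phenyl triflate (aryne precursor) | COc1cc(OCC=C)c(CC=C(C)C)c(OS(=O)(=O)C(F)(F)F)c1[Si](C)(C)C | intermediate
15 | (5S,6S)-5,6-dimethoxy-5,6-dimethyl-1,4-dioxan-2-one | O=C1CO[C@](C)(OC)[C@@](C)(OC)O1 | starting material
16 | 4-(allyloxy)benzaldehyde | O=Cc1ccc(OCC=C)cc1 | starting material
17 | lithium enolate of 15 | [Li]OC1=CO[C@](C)(OC)[C@@](C)(OC)O1 | intermediate (not isolated)
18 | (3R,5S,6S)-3-[(R)-[4-(allyloxy)phenyl](hydroxy)methyl]-5,6-dimethoxy-5,6-dimethyl-1,4-dioxan-2-one | O=C1[C@@H]([C@H](O)c2ccc(OCC=C)cc2)O[C@](C)(OC)[C@@](C)(OC)O1 | intermediate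
19 | methyl (2R,3R)-3-[4-(allyloxy)phenyl]-2,3-dihydroxypropanoate | COC(=O)[C@H](O)[C@H](O)c1ccc(OCC=C)cc1 | intermediate
20 | methyl (2R,3R)-3-[4-(allyloxy)phenyl]-2-(tert-butyldimethylsilyloxy)-3-hydroxypropanoate | COC(=O)[C@H](O[Si](C)(C)C(C)(C)C)[C@H](O)c1ccc(OCC=C)cc1 | intermediate
21 | methyl (2R,3R)-3-[4-(allyloxy)phenyl]-2-(tert-butyldimethylsilyloxy)-3-(trimethylsilyloxy)propanoate | COC(=O)[C@H](O[Si](C)(C)C(C)(C)C)[C@H](O[Si](C)(C)C)c1ccc(OCC=C)cc1 | intermediate (not isolated)
22 | 5-(allyloxy)-3-methoxy-6-(3-methylbut-2-enyl)benzyne (aryne carbons are the future C8a and C4a) | COC1=CC(OCC=C)=C(CC=C(C)C)C#C1 | intermediate (not isolated)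
23 | potassium salt of the C4a aryl anion of methyl (2R,3R)-3-[4-(allyloxy)phenyl]-3-[3-(allyloxy)-5-methoxy-2-(3-methylbut-2-enyl)phenoxy]-2-(tert-butyldimethylsilyloxy)propanoate | [K+].COC(=O)[C@H](O[Si](C)(C)C(C)(C)C)[C@@H](c1ccc(OCC=C)cc1)Oc1[c-]c(OC)cc(OCC=C)c1CC=C(C)C | intermediate (not isolated)
24 | (2R,3R)-7-(allyloxy)-2-[4-(allyloxy)phenyl]-3-(tert-butyldimethylsilyloxy)-5-methoxy-8-(3-methylbut-2-enyl)chroman-4-one | COc1cc(OCC=C)c(CC=C(C)C)c2c1C(=O)[C@H](O[Si](C)(C)C(C)(C)C)[C@@H](c1ccc(OCC=C)cc1)O2 | intermediate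
25 | (2R,3S,4S)-7-(allyloxy)-2-[4-(allyloxy)phenyl]-3-(tert-butyldimethylsilyloxy)-5-methoxy-8-(3-methylbut-2-enyl)chroman-4-ol | COc1cc(OCC=C)c(CC=C(C)C)c2c1[C@H](O)[C@H](O[Si](C)(C)C(C)(C)C)[C@@H](c1ccc(OCC=C)cc1)O2 | intermediate
26 | (2R,3S,4S)-7-(allyloxy)-2-[4-(allyloxy)phenyl]-5-methoxy-8-(3-methylbut-2-enyl)chromane-3,4-diol | COc1cc(OCC=C)c(CC=C(C)C)c2c1[C@H](O)[C@H](O)[C@@H](c1ccc(OCC=C)cc1)O2 | intermediate
27 | 5-O-methyl-8-prenylafzelechin-4β-ol, (2R,3S,4S)-2-(4-hydroxyphenyl)-5-methoxy-8-(3-methylbut-2-enyl)chromane-3,4,7-triol | COc1cc(O)c(CC=C(C)C)c2c1[C@H](O)[C@H](O)[C@@H](c1ccc(O)cc1)O2 | target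

**Step count and risks**

Total: 14 steps. Longest linear sequence: 11 steps (steps 1–7, then 11–14); the hydroxy ester arm (steps 8–10) joins at step 11.

Step 11 (aryne annulation). What may go wrong:
- the unmasked alkoxide may fragment by retro-aldol or take over the neighbouring silyl group before it meets the aryne;
- the aryl anion may be protonated instead of acylated;
- the alkoxide may enter at C4a.

Fallback, by the classical chalcone epoxide route, from 7 and 16 back to 24: bromine–lithium exchange on 7 (n-BuLi, THF, −78 °C) and acylation with N-methoxy-N-methylacetamide would give 1-[6-methoxy-2,4-bis(methoxymethoxy)-3-(3-methylbut-2-enyl)phenyl]ethanone F1. Claisen–Schmidt condensation with 16 (KOH, EtOH) would give the chalcone (E)-3-[4-(allyloxy)phenyl]-1-[6-methoxy-2,4-bis(methoxymethoxy)-3-(3-methylbut-2-enyl)phenyl]prop-2-en-1-one F2. Juliá–Colonna epoxidation (poly-L-leucine, urea–H2O2, DBU, THF) would give the (2R,3S)-epoxy ketone F3. HCl in MeOH would remove both MOM groups, and the freed C8a phenol would open the epoxide at the benzylic carbon with inversion to give (2R,3R)-2-[4-(allyloxy)phenyl]-3,7-dihydroxy-5-methoxy-8-(3-methylbut-2-enyl)chroman-4-one F4. Allyl bromide and K2CO3 in acetone would alkylate only the O7 phenol to give the 7-O-allyl dihydroflavonol F5, and TBSOTf with 2,6-lutidine would silylate O3 and return to 24.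

Step 12 (C4 reduction). What may go wrong: poor facial selectivity, because the peri C5 methoxy group may hinder the equatorial approach and favour the 3,4-trans alcohol.

Fallback, from 24 back to 25, by reduction with the opposite sense followed by inversion: NaBH4 (MeOH–THF, 0 °C), which attacks axially, would give the 3,4-trans alcohol (2R,3S,4R)-7-(allyloxy)-2-[4-(allyloxy)phenyl]-3-(tert-butyldimethylsilyloxy)-5-methoxy-8-(3-methylbut-2-enyl)chroman-4-ol F6. Mitsunobu inversion (4-nitrobenzoic acid, PPh3, DIAD, THF) would give the 3,4-cis 4-nitrobenzoate F7, and K2CO3 in MeOH would cleave the ester to 25. A silyl shift between O3 and O4 at this point would be harmless, since step 13 removes the group.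

Step 10 (monosilylation). What may go wrong: poor site selectivity between the two hydroxyls, or a silyl shift from O2 to O3 under the basic conditions.

Fallback, from 18 back to 20, by masking the benzylic hydroxyl while it is still the only free one: TrocCl and pyridine (CH2Cl2, 0 °C) would give the 2,2,2-trichloroethyl carbonate of 18 F8. TMSCl in MeOH would give methyl (2R,3R)-3-[4-(allyloxy)phenyl]-2-hydroxy-3-[(2,2,2-trichloroethoxy)carbonyloxy]propanoate F9. TBSOTf and 2,6-lutidine would give its 2-O-tert-butyldimethylsilyl ether F10, and zinc dust in AcOH–THF would remove the carbonate under non-basic conditions to give 20.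

**Further compounds**

F1 | step 11 | 1-[6-methoxy-2,4-bis(methoxymethoxy)-3-(3-methylbut-2-enyl)phenyl]ethanone | COc1cc(OCOC)c(CC=C(C)C)c(OCOC)c1C(C)=O
F2 | step 11 | (E)-3-[4-(allyloxy)phenyl]-1-[6-methoxy-2,4-bis(methoxymethoxy)-3-(3-methylbut-2-enyl)phenyl]prop-2-en-1-one | COc1cc(OCOC)c(CC=C(C)C)c(OCOC)c1C(=O)/C=C/c1ccc(OCC=C)cc1
F3 | step 11 | [(2R,3S)-3-[4-(allyloxy)phenyl]oxiran-2-yl][6-methoxy-2,4-bis(methoxymethoxy)-3-(3-methylbut-2-enyl)phenyl]methanone | COc1cc(OCOC)c(CC=C(C)C)c(OCOC)c1C(=O)[C@@H]1O[C@H]1c1ccc(OCC=C)cc1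
F4 | step 11 | (2R,3R)-2-[4-(allyloxy)phenyl]-3,7-dihydroxy-5-methoxy-8-(3-methylbut-2-enyl)chroman-4-one | COc1cc(O)c(CC=C(C)C)c2c1C(=O)[C@H](O)[C@@H](c1ccc(OCC=C)cc1)O2
F5 | step 11 | (2R,3R)-7-(allyloxy)-2-[4-(allyloxy)phenyl]-3-hydroxy-5-methoxy-8-(3-methylbut-2-enyl)chroman-4-one | COc1cc(OCC=C)c(CC=C(C)C)c2c1C(=O)[C@H](O)[C@@H](c1ccc(OCC=C)cc1)O2
F6 | step 12 | (2R,3S,4R)-7-(allyloxy)-2-[4-(allyloxy)phenyl]-3-(tert-butyldimethylsilyloxy)-5-methoxy-8-(3-methylbut-2-enyl)chroman-4-ol | COc1cc(OCC=C)c(CC=C(C)C)c2c1[C@@H](O)[C@H](O[Si](C)(C)C(C)(C)C)[C@@H](c1ccc(OCC=C)cc1)O2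
F7 | step 12 | (2R,3R,4S)-7-(allyloxy)-2-[4-(allyloxy)phenyl]-3-(tert-butyldimethylsilyloxy)-5-methoxy-8-(3-methylbut-2-enyl)chroman-4-yl 4-nitrobenzoate | COc1cc(OCC=C)c(CC=C(C)C)c2c1[C@H](OC(=O)c1ccc(cc1)[N+](=O)[O-])[C@H](O[Si](C)(C)C(C)(C)C)[C@@H](c1ccc(OCC=C)cc1)O2
F8 | step 10 | (3R,5S,6S)-3-[(R)-[4-(allyloxy)phenyl][(2,2,2-trichloroethoxy)carbonyloxy]methyl]-5,6-dimethoxy-5,6-dimethyl-1,4-dioxan-2-one | O=C1[C@@H]([C@H](OC(=O)OCC(Cl)(Cl)Cl)c2ccc(OCC=C)cc2)O[C@](C)(OC)[C@@](C)(OC)O1
F9 | step 10 | methyl (2R,3R)-3-[4-(allyloxy)phenyl]-2-hydroxy-3-[(2,2,2-trichloroethoxy)carbonyloxy]propanoate | COC(=O)[C@H](O)[C@H](OC(=O)OCC(Cl)(Cl)Cl)c1ccc(OCC=C)cc1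
F10 | step 10 | methyl (2R,3R)-3-[4-(allyloxy)phenyl]-2-(tert-butyldimethylsilyloxy)-3-[(2,2,2-trichloroethoxy)carbonyloxy]propanoate | COC(=O)[C@H](O[Si](C)(C)C(C)(C)C)[C@H](OC(=O)OCC(Cl)(Cl)Cl)c1ccc(OCC=C)cc1
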